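The plan cuts the bond between C3 of the lactone ring (ring B) and the first side-chain carbon C1'. C3 is the only carbinol carbon of ring B, flanked by benzylic C4, and its oxygen can reach the ester carbon C1 through a six-membered ring; it is therefore unmasked as an aldehyde on a benzoate (fragment A). The complete side chain, with the (R)-carbinol succinate in place, is a terminal olefin (fragment B) that becomes a dialkylzinc in the flask. One ligand-controlled, Ti(OiPr)4-mediated addition forms C3–C1', sets (3R) and lets the C3 oxygen close ring B onto the ortho ester. A single hydrogenolysis then frees both phenols and the acid.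

Key step: step 6

Remark: the structure is read as the (3R)-5,8-dihydroxy-3,4-dihydroisocoumarin whose C3 carries a (4R)-4-(3-carboxypropanoyloxy)pentyl chain, a 1,5-syn pair of oxygenated centers; ring atoms are numbered C1 (carbonyl), O2, C3, C4, side-chain carbons C1' to C5' outward from C3, the arene is ring A and the lactone ring is ring B.

Step 1
Reactants: 1 methyl 2,5-dihydroxybenzoate; 2 allyl bromide
Product: 3 methyl 5-(allyloxy)-2-hydroxybenzoate
Conditions: K2CO3 (1.1 equiv), acetone, reflux
Reagents that add atoms: none
Why: Williamson etherification; the 2-OH is held in a hydrogen bond to the ester carbonyl, so with one equivalent of 2 the freer and more nucleophilic 5-phenoxide should be alkylated selectively.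

Step 2
Reactants: 3 methyl 5-(allyloxy)-2-hydroxybenzoate
Product: 4 methyl 2-allyl-3,6-dihydroxybenzoate
Conditions: N,N-diethylaniline, 190 °C, argon
Reagents that add atoms: none
Why: Aromatic Claisen rearrangement ([3,3]-sigmatropic shift, then tautomerization); the chelated salicylate unit fixes double-bond character between the allyloxy carbon and the ring carbon next to the ester, and a meta acceptor group also draws the migration towards itself, so the allyl group should end up between the oxygen and the ester.

Step 3
Reactants: 4 methyl 2-allyl-3,6-dihydroxybenzoate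
Product: 5 methyl 2-allyl-3,6-bis(benzyloxy)benzoate
Conditions: BnBr (2.5 equiv), K2CO3, Bu4NI (cat.), DMF, 60 °C, argon
Reagents that add atoms: benzyl bromide, BrCc1ccccc1
Why: Twofold Williamson benzylation; warm DMF and iodide catalysis should overcome the hydrogen-bonded 6-OH and the flanked 3-OH, and argon keeps the hydroquinone from air oxidation.

Step 4
Reactants: 5 methyl 2-allyl-3,6-bis(benzyloxy)benzoate
Product: 6 methyl 3,6-bis(benzyloxy)-2-(2-oxoethyl)benzoate
Conditions: OsO4 (2 mol%), NaIO4, 2,6-lutidine, dioxane/H2O, rt
Reagents that add atoms: sodium periodate (NaIO4), [Na+].[O-]I(=O)(=O)=O, whose oxygen reaches the aldehyde through OsO4, O=[Os](=O)(=O)=O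
Why: Lemieux–Johnson cleavage (catalytic osmylation, then periodate glycol scission) removes the terminal CH2 and leaves the arylacetaldehyde; the buffered medium should spare the benzyl ethers and the ester.

Step 5
Reactants: 7 (R)-pent-4-en-2-ol; 8 4-(benzyloxy)-4-oxobutanoic acid
Product: 9 benzyl (2R)-pent-4-en-2-yl butanedioate
Conditions: EDC·HCl, DMAP (cat.), CH2Cl2, 0 °C to rt
Reagents that add atoms: none
Why: Steglich-type carbodiimide esterification forms only the acyl–oxygen bond, so the (R) carbinol center of 7 is carried through untouched.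

Step 6
Reactants: 9 benzyl (2R)-pent-4-en-2-yl butanedioate; 6 methyl 3,6-bis(benzyloxy)-2-(2-oxoethyl)benzoate
Product: 13 benzyl (2R)-5-[(3R)-5,8-bis(benzyloxy)-1-oxo-3,4-dihydro-1H-2-benzopyran-3-yl]pentan-2-yl butanedioate, via alkyldiethylborane 10 (not isolated), via dialkylzinc 11 (not isolated), via hydroxy ester 12 (not isolated)
Conditions: 9 (4 equiv), Et2BH (from Et3B, BH3·SMe2), Et2O, 0 °C to rt; evaporate; Et2Zn, 0 °C; evaporate (removes Et2Zn, Et3B); then 6, Ti(OiPr)4 (2 equiv), (1S,2S)-1,2-bis(trifluoromethanesulfonamido)cyclohexane (8 mol%), toluene, −20 °C; 1 M HCl; TsOH·H2O (cat.), toluene, 40 °C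
Reagents that add atoms: none
Why: Anti-Markovnikov hydroboration of 9 and boron–zinc exchange give dialkylzinc 11, whose primary alkyl group is passed through the chiral complex formed from Ti(OiPr)4 and the bis(sulfonamide) ligand to the titanium-bound aldehyde carbon of 6. The closest known reaction type is the enantioselective addition of ester-bearing dialkylzincs to aldehydes catalysed by Ti(OiPr)4 and trans-1,2-bis(trifluoromethanesulfonamido)cyclohexane. Ring B then closes by 6-exo-trig acyl substitution of the C3 oxygen on the ortho methyl ester (lactonization), completed by catalytic TsOH. The C3 center is set by the catalyst alone: the (1R,2R) ligand is known to send alkyl groups to the Si face of aldehydes, so the (1S,2S) ligand should deliver C1' to the Re face and give (3R), while the (4'R) center five bonds away is a spectator. The step needs aldehyde-over-ester chemoselectivity and addition faster than enolization of the arylacetaldehyde; the low basicity and low carbonyl reactivity of dialkylzincs at −20 °C and the doubly ortho-flanked ester should secure both, and thorough removal of Et2Zn and Et3B prevents ethyl transfer.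

Step 7
Reactants: 13 benzyl (2R)-5-[(3R)-5,8-bis(benzyloxy)-1-oxo-3,4-dihydro-1H-2-benzopyran-3-yl]pentan-2-yl butanedioate
Product: 14 4-{[(2R)-5-[(3R)-5,8-dihydroxy-1-oxo-3,4-dihydro-1H-2-benzopyran-3-yl]pentan-2-yl]oxy}-4-oxobutanoic acid (CNP0599867.1)
Conditions: H2 (1 atm), Pd/C (10%), EtOAc, rt
Reagents that add atoms: none
Why: Catalytic hydrogenolysis cleaves the two aryl benzyl ethers and the benzyl ester in one operation; the lactone C3–O bond is homobenzylic and both stereocenters are remote from any reducible site, so they should survive.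

Compound list
1 | methyl 2,5-dihydroxybenzoate | COC(=O)c1cc(O)ccc1O | starting material
2 | allyl bromide (3-bromoprop-1-ene) | C=CCBr | starting material
3 | methyl 5-(allyloxy)-2-hydroxybenzoate | COC(=O)c1cc(OCC=C)ccc1O | intermediate
4 | methyl 2-allyl-3,6-dihydroxybenzoate | COC(=O)c1c(O)ccc(O)c1CC=C | intermediate
5 | methyl 2-allyl-3,6-bis(benzyloxy)benzoate | COC(=O)c1c(OCc2ccccc2)ccc(OCc2ccccc2)c1CC=C | intermediate
6 | methyl 3,6-bis(benzyloxy)-2-(2-oxoethyl)benzoate | COC(=O)c1c(OCc2ccccc2)ccc(OCc2ccccc2)c1CC=O | intermediate
7 | (R)-pent-4-en-2-ol | C[C@H](CC=C)O | starting material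
8 | 4-(benzyloxy)-4-oxobutanoic acid (monobenzyl succinate) | OC(=O)CCC(=O)OCc1ccccc1 | starting material
9 | benzyl (2R)-pent-4-en-2-yl butanedioate | C[C@H](CC=C)OC(=O)CCC(=O)OCc1ccccc1 | intermediate
10 | benzyl (2R)-5-(diethylboranyl)pentan-2-yl butanedioate (formed in the flask) | C[C@H](CCCB(CC)CC)OC(=O)CCC(=O)OCc1ccccc1 | intermediate
11 | bis[(4R)-4-{[4-(benzyloxy)-4-oxobutanoyl]oxy}pentyl]zinc (formed in the flask) | C[C@H](CCC[Zn]CCC[C@@H](C)OC(=O)CCC(=O)OCc1ccccc1)OC(=O)CCC(=O)OCc1ccccc1 | intermediate
12 | methyl 3,6-bis(benzyloxy)-2-[(2R,6R)-6-{[4-(benzyloxy)-4-oxobutanoyl]oxy}-2-hydroxyheptyl]benzoate (formed in the flask) | COC(=O)c1c(OCc2ccccc2)ccc(OCc2ccccc2)c1C[C@H](O)CCC[C@@H](C)OC(=O)CCC(=O)OCc1ccccc1 | intermediate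
13 | benzyl (2R)-5-[(3R)-5,8-bis(benzyloxy)-1-oxo-3,4-dihydro-1H-2-benzopyran-3-yl]pentan-2-yl butanedioate | C[C@H](CCC[C@@H]1Cc2c(OCc3ccccc3)ccc(OCc3ccccc3)c2C(=O)O1)OC(=O)CCC(=O)OCc1ccccc1 | intermediate
14 | 4-{[(2R)-5-[(3R)-5,8-dihydroxy-1-oxo-3,4-dihydro-1H-2-benzopyran-3-yl]pentan-2-yl]oxy}-4-oxobutanoic acid | C[C@H](CCC[C@@H]1Cc2c(O)ccc(O)c2C(=O)O1)OC(=O)CCC(=O)O | target

Total step count: 7. Longest linear sequence: 6 steps (steps 1, 2, 3, 4, 6, 7).

Steps most likely to fail

Step 6. Enolization and self-condensation of the arylacetaldehyde may outrun alkyl transfer, incomplete boron–zinc exchange may lead to competing ethyl transfer, and facial selectivity on an unbranched arylacetaldehyde may be poor. The fallback sets out from 6 and still forms the C3–C1' bond, now with a three-carbon unit. Asymmetric allylboration with the B-allyldiisopinocampheylborane made from (−)-α-pinene ((+)-Ipc2BOMe, allylMgBr, Et2O, −78 °C, then NaOH/H2O2) is used; this is the enantiomer of the reagent that turns benzaldehyde into (S)-1-phenylbut-3-en-1-ol. It should add to the Re face and give the hydroxy ester methyl 3,6-bis(benzyloxy)-2-[(2R)-2-hydroxypent-4-en-1-yl]benzoate F1, which catalytic TsOH in toluene should close to (3R)-3-allyl-5,8-bis(benzyloxy)-3,4-dihydro-1H-2-benzopyran-1-one F2. The rest of the chain comes from (R)-but-3-en-2-ol and 8 under the conditions of step 5, giving benzyl (2R)-but-3-en-2-yl butanedioate F3. Cross-metathesis of F2 with excess F3 (second-generation Hoveyda–Grubbs catalyst, CH2Cl2, 40 °C) should give benzyl (2R,3E)-5-[(3R)-5,8-bis(benzyloxy)-1-oxo-3,4-dihydro-1H-2-benzopyran-3-yl]pent-3-en-2-yl butanedioate F4. Diimide reduction (2-nitrobenzenesulfonyl hydrazide, Et3N, CH2Cl2, rt) saturates the C2'=C3' bond without touching the benzyl groups or the allylic C–O bond, and the route is rejoined at 13.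

Step 2. The allyl group may migrate to the other free ortho position (away from the ester), or the ortho-allylphenol may ring-close to a dihydrobenzofuran at the high temperature. The fallback sets out from 1 and replaces sigmatropic control by electronic control. Oxidation with Ag2O (MgSO4, Et2O, rt) should give the quinone methyl 3,6-dioxocyclohexa-1,4-diene-1-carboxylate F5. Conjugate allylation with allyltributylstannane (Bu3SnCH2CH=CH2) and BF3·OEt2 in CH2Cl2 at −78 °C should place the allyl group on the ring carbon next to the ester, which is β to both the ester and a quinone carbonyl and therefore the most electrophilic position. Tautomerization of the adduct to the hydroquinone returns the route at 4.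

Step 4. The transient 1,2-diol may lactonize onto the neighbouring ester before glycol scission, and the arylacetaldehyde may enolize, oxidize in air or self-condense during isolation. The fallback sets out from 5 and stores the aldehyde in masked form. Ozonolysis (O3, CH2Cl2/MeOH, −78 °C, indicator dye to stop at the alkene; Me2S) followed by HC(OMe)3 and catalytic TsOH in MeOH should give the acetal methyl 3,6-bis(benzyloxy)-2-(2,2-dimethoxyethyl)benzoate F6, which has no free hydroxyl and can be purified and kept. Brief treatment with aqueous CF3CO2H in CH2Cl2 releases 6 immediately before step 6.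

Further compounds
F1 | step 6 | methyl 3,6-bis(benzyloxy)-2-[(2R)-2-hydroxypent-4-en-1-yl]benzoate | COC(=O)c1c(OCc2ccccc2)ccc(OCc2ccccc2)c1C[C@H](O)CC=C
F2 | step 6 | (3R)-3-allyl-5,8-bis(benzyloxy)-3,4-dihydro-1H-2-benzopyran-1-one | C=CC[C@@H]1Cc2c(OCc3ccccc3)ccc(OCc3ccccc3)c2C(=O)O1
F3 | step 6 | benzyl (2R)-but-3-en-2-yl butanedioate | C[C@H](C=C)OC(=O)CCC(=O)OCc1ccccc1
F4 | step 6 | benzyl (2R,3E)-5-[(3R)-5,8-bis(benzyloxy)-1-oxo-3,4-dihydro-1H-2-benzopyran-3-yl]pent-3-en-2-yl butanedioate | C[C@H](/C=C/C[C@@H]1Cc2c(OCc3ccccc3)ccc(OCc3ccccc3)c2C(=O)O1)OC(=O)CCC(=O)OCc1ccccc1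
F5 | step 2 | methyl 3,6-dioxocyclohexa-1,4-diene-1-carboxylate | COC(=O)C1=CC(=O)C=CC1=O
F6 | step 4 | methyl 3,6-bis(benzyloxy)-2-(2,2-dimethoxyethyl)benzoate | COC(=O)c1c(OCc2ccccc2)ccc(OCc2ccccc2)c1CC(OC)OC
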